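**Plan**

1. The retrosynthesis first cuts the O7–benzyl bond, then opens ring B at C6′–C1′ and C2′–C3′. This gives 4-chloro-2,3-dimethoxycyclobutenone (C3′–C6′, from dimethyl squarate) and a chroman-3-yl-substituted (Z)-2-methoxyethenylstannane (C1′, C2′).
2. The cut is possible because ring B carries four contiguous oxygens on C2′–C5′, with only O3′ free, next to an unsubstituted C6′. The ketene carbon of the opened cyclobutenone becomes C3′–OH, the two squarate methoxy carbons become C4′ and C5′, the CHCl carbon becomes C6′, and the enol ether carbon becomes C2′–OMe.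
3. The stannane goes back through enol triflate, methoxymethyl ketone and Weinreb amide to 7-benzyloxy-8-methoxychroman-3-carboxylic acid. Its C3–H and C4–H bonds come from hydrogenation of the 2H-chromene acid, and ring C is cut at O1–C2 and C3–C4 into a salicylaldehyde and tert-butyl acrylate.
4. Forward order: ring A aldehyde from 2-methoxyresorcinol, then ring C, then the stereocentre, then the side chain. Ring B is built last on the intact chroman, and debenzylation ends the route.
5. The single stereocentre C3 is set by catalyst-controlled asymmetric hydrogenation of the chromene-3-carboxylic acid and carried through unchanged. Its descriptor is R while C3 bears the acid-derived carbon and S once the aryl group is attached; the spatial arrangement is the same throughout.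

Key step: step 12

Assumption: the target stereocentre is read from the SMILES as 3S (C2 > C1′ > C4 > H), and the (Sa,S) enantiomer of the spiro ligand L in step 5 is taken to give the 3R acid; if the sense proves opposite, the mirror-image ligand is used. L = 7-[bis(3,5-di-tert-butylphenyl)phosphanyl]-7′-[(4S)-4-benzyl-4,5-dihydrooxazol-2-yl]-1,1′-spirobiindane; BArF = B[3,5-(CF3)2C6H3]4.

**Route**

Step 1
Reactants: 1 2-methoxybenzene-1,3-diol (2-methoxyresorcinol)
Product: 3 2,4-dihydroxy-3-methoxybenzaldehyde, via aryliminium chloride 2 (not isolated)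
Conditions: POCl3, DMF, MeCN, 0 °C to rt; then H2O, 50 °C
Reagents that add atoms: N,N-dimethylformamide, CN(C)C=O; water, O
Why: Vilsmeier–Haack formylation attacks the position ortho to one hydroxyl and para to the other (C4 and C6 are equivalent by symmetry), and hydrolysis of the iminium salt releases the aldehyde.

Step 2
Reactants: 3 2,4-dihydroxy-3-methoxybenzaldehyde
Product: 4 4-(benzyloxy)-2-hydroxy-3-methoxybenzaldehyde
Conditions: BnBr (1.05 equiv), NaHCO3, KI (cat.), MeCN, 80 °C
Reagents that add atoms: benzyl bromide, BrCc1ccccc1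
Why: Williamson etherification with a weak base should alkylate only the 4-hydroxyl, which is para to the formyl group and more acidic, while the 2-hydroxyl stays hydrogen-bonded to the carbonyl.

Step 3
Reactants: 4 4-(benzyloxy)-2-hydroxy-3-methoxybenzaldehyde; 5 tert-butyl acrylate
Product: 6 tert-butyl 7-(benzyloxy)-8-methoxy-2H-chromene-3-carboxylate
Conditions: DABCO (1 equiv), 5 (5 equiv), 1,4-dioxane/H2O, 80 °C
Reagents that add atoms: none
Why: The amine-mediated oxa-Michael/aldol condensation of a salicylaldehyde with an acrylate (Morita–Baylis–Hillman-type chromene annulation) forms O1–C2 and C3–C4 with loss of water, and the tert-butyl ester suppresses lactonisation to a coumarin.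

Step 4
Reactants: 6 tert-butyl 7-(benzyloxy)-8-methoxy-2H-chromene-3-carboxylate
Product: 7 7-(benzyloxy)-8-methoxy-2H-chromene-3-carboxylic acid
Conditions: TFA/CH2Cl2 (1:4), 0 °C to rt
Reagents that add atoms: none
Why: Acidolysis of the tert-butyl ester frees the carboxylic acid needed as the directing group for hydrogenation, under conditions mild and short enough to spare the benzyl aryl ether.

Step 5
Reactants: 7 7-(benzyloxy)-8-methoxy-2H-chromene-3-carboxylic acid
Product: 8 (3R)-7-(benzyloxy)-8-methoxychroman-3-carboxylic acid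
Conditions: [Ir(cod)(L)]BArF (1 mol %), H2 (6 atm), Et3N (0.5 equiv), MeOH, rt
Reagents that add atoms: none
Why: Carboxylate-directed iridium-catalysed asymmetric hydrogenation of a β-aryl-α-substituted acrylic acid adds H2 across C3=C4 from the face fixed by the chiral spiro phosphine–oxazoline ligand, so C3 is set by catalyst control, and the homogeneous catalyst leaves the benzyl ether intact.

Step 6
Reactants: 8 (3R)-7-(benzyloxy)-8-methoxychroman-3-carboxylic acid
Product: 9 (3R)-7-(benzyloxy)-N,8-dimethoxy-N-methylchroman-3-carboxamide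
Conditions: MeNH(OMe)·HCl, EDC·HCl, HOBt, N-methylmorpholine, CH2Cl2, 0 °C to rt
Reagents that add atoms: N,O-dimethylhydroxylamine hydrochloride, CNOC.Cl
Why: Carbodiimide/HOBt amide coupling gives the Weinreb amide without any base strong enough to enolise C3.

Step 7
Reactants: 9 (3R)-7-(benzyloxy)-N,8-dimethoxy-N-methylchroman-3-carboxamide
Product: 10 1-[(3R)-7-(benzyloxy)-8-methoxychroman-3-yl]-2-methoxyethan-1-one
Conditions: Bu3SnCH2OMe, n-BuLi, THF, −78 °C; then 9, −78 °C; AcOH quench at −78 °C
Reagents that add atoms: tributyl(methoxymethyl)stannane, CCCC[Sn](CCCC)(CCCC)COC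
Why: The Weinreb ketone synthesis with (methoxymethyl)lithium from tin–lithium exchange stops at the ketone oxidation level, and the cold acidic quench keeps the now enolisable C3 away from base.

Step 8
Reactants: 10 1-[(3R)-7-(benzyloxy)-8-methoxychroman-3-yl]-2-methoxyethan-1-one
Product: 11 (Z)-1-[(3R)-7-(benzyloxy)-8-methoxychroman-3-yl]-2-methoxyethenyl trifluoromethanesulfonate
Conditions: KN(SiMe3)2 (1.1 equiv), THF, −78 °C (ketone added to base); PhNTf2, −78 to −40 °C
Reagents that add atoms: N-phenylbis(trifluoromethanesulfonimide), O=S(=O)(N(c1ccccc1)S(=O)(=O)C(F)(F)F)C(F)(F)F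
Why: Kinetic deprotonation by the bulky amide base should take the unhindered OCH2 proton and not the ring methine at C3, and O-triflation of the chelated enolate (enolate oxygen and methoxy cis) should give the Z enol triflate.

Step 9
Reactants: 11 (Z)-1-[(3R)-7-(benzyloxy)-8-methoxychroman-3-yl]-2-methoxyethenyl trifluoromethanesulfonate
Product: 12 {(Z)-1-[(3R)-7-(benzyloxy)-8-methoxychroman-3-yl]-2-methoxyethenyl}trimethylstannane
Conditions: Me3SnSnMe3 (1.2 equiv), Pd(PPh3)4 (5 mol %), LiCl (3 equiv), THF, 65 °C; chromatography on Et3N-deactivated silica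
Reagents that add atoms: hexamethylditin, C[Sn](C)(C)[Sn](C)(C)C
Why: Palladium-catalysed stannylation of an enol triflate with a distannane proceeds with retention of alkene geometry, and the trimethylstannyl group is chosen because it should transfer faster than tributylstannyl from the hindered α-branched carbon in step 12.

Step 10
Reactants: 13 dimethyl squarate (3,4-dimethoxycyclobut-3-ene-1,2-dione)
Product: 14 4-hydroxy-2,3-dimethoxycyclobut-2-en-1-one (racemic)
Conditions: LiAlH(OtBu)3 (1.0 equiv), THF, −78 to −20 °C; aq. potassium sodium tartrate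
Reagents that add atoms: none
Why: The bulky, mild hydride reduces one of the two equivalent ketone carbonyls by 1,2-addition and should stop at the hydroxycyclobutenone, and the neutral work-up avoids acid-induced loss of methanol.

Step 11
Reactants: 14 4-hydroxy-2,3-dimethoxycyclobut-2-en-1-one
Product: 15 4-chloro-2,3-dimethoxycyclobut-2-en-1-one (racemic)
Conditions: PPh3, CCl4, CH2Cl2, 0 °C to rt; used without storage
Reagents that add atoms: tetrachloromethane, ClC(Cl)(Cl)Cl
Why: The Appel reaction replaces the secondary, carbonyl-activated hydroxyl by chloride through SN2 displacement of the oxyphosphonium group under neutral conditions, which avoids the acid that would ionise this vinylogous system.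

Step 12
Reactants: 12 {(Z)-1-[(3R)-7-(benzyloxy)-8-methoxychroman-3-yl]-2-methoxyethenyl}trimethylstannane; 15 4-chloro-2,3-dimethoxycyclobut-2-en-1-one
Product: 19 (3S)-7-(benzyloxy)-3-(3-hydroxy-2,4,5-trimethoxyphenyl)-8-methoxychroman, via 4-alkenylcyclobutenone 16 (not isolated), via dienylketene 17 (not isolated), via cyclohexadienone 18 (not isolated)
Conditions: Pd2(dba)3 (2.5 mol %), P(2-furyl)3 (10 mol %), CuI (10 mol %), 15 (1.5 equiv), 1,4-dioxane, 50 °C, then 100 °C
Reagents that add atoms: none
Why: Oxidative addition of the C4–Cl bond of 15 to zerovalent palladium gives an η3-oxocyclobutenyl complex, the alkenyl group of 12 is transferred from tin (the β-methoxy group makes the tin-bearing carbon nucleophilic), and reductive elimination at the unsubstituted terminus forms C6′–C1′ in 16 with retention of alkene geometry. At 100 °C 16 opens by reversible conrotatory 4π electrocyclic ring opening to dienylketene 17, whose thermal disrotatory 6π electrocyclisation joins the ketene carbon to the methoxy-bearing alkene carbon (C3′–C2′) and closes ring B as cyclohexadienone 18, which enolises to phenol 19. The closest known reaction type is the palladium-catalysed coupling of 4-chlorocyclobutenones with alkenylstannanes with in situ ring expansion to phenols. No stereocentre is created in 19, because C4 of 16 and the sp3 carbon of 18 are transient and C3 of the chroman is not touched. The selectivity needed is regiochemical and is secured by connectivity: coupling occurs at the less hindered CHCl terminus, only one hexatriene array exists, and so the ketene carbon becomes C3′–OH between the squarate-derived 4′-OMe and the enol-ether-derived 2′-OMe. The alkene geometry of 12 does not affect the outcome since C2′ becomes aromatic, and the excess of 15 is meant to outrun protodestannylation.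

Step 13
Reactants: 19 (3S)-7-(benzyloxy)-3-(3-hydroxy-2,4,5-trimethoxyphenyl)-8-methoxychroman
Product: 20 (3S)-3-(3-hydroxy-2,4,5-trimethoxyphenyl)-8-methoxychroman-7-ol
Conditions: H2 (1 atm), 10% Pd/C, EtOAc/MeOH, rt
Reagents that add atoms: none
Why: Catalytic hydrogenolysis cleaves the O–benzyl bond of the aryl benzyl ether while the methyl ethers, the free phenol and the C3 stereocentre are inert.

**Compound list**

1 | 2-methoxybenzene-1,3-diol (2-methoxyresorcinol) | COc1c(O)cccc1O | starting material
2 | N-[(2,4-dihydroxy-3-methoxyphenyl)methylidene]-N-methylmethanaminium chloride | C[N+](C)=Cc1ccc(O)c(OC)c1O.[Cl-] | intermediate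
3 | 2,4-dihydroxy-3-methoxybenzaldehyde | O=Cc1ccc(O)c(OC)c1O | intermediate
4 | 4-(benzyloxy)-2-hydroxy-3-methoxybenzaldehyde | O=Cc1ccc(OCc2ccccc2)c(OC)c1O | intermediate
5 | tert-butyl acrylate | C=CC(=O)OC(C)(C)C | starting material
6 | tert-butyl 7-(benzyloxy)-8-methoxy-2H-chromene-3-carboxylate | CC(C)(C)OC(=O)C1=Cc2ccc(OCc3ccccc3)c(OC)c2OC1 | intermediate
7 | 7-(benzyloxy)-8-methoxy-2H-chromene-3-carboxylic acid | OC(=O)C1=Cc2ccc(OCc3ccccc3)c(OC)c2OC1 | intermediate
8 | (3R)-7-(benzyloxy)-8-methoxychroman-3-carboxylic acid | OC(=O)[C@H]1COc2c(ccc(OCc3ccccc3)c2OC)C1 | intermediate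
9 | (3R)-7-(benzyloxy)-N,8-dimethoxy-N-methylchroman-3-carboxamide | CON(C)C(=O)[C@H]1COc2c(ccc(OCc3ccccc3)c2OC)C1 | intermediate
10 | 1-[(3R)-7-(benzyloxy)-8-methoxychroman-3-yl]-2-methoxyethan-1-one | COCC(=O)[C@H]1COc2c(ccc(OCc3ccccc3)c2OC)C1 | intermediate
11 | (Z)-1-[(3R)-7-(benzyloxy)-8-methoxychroman-3-yl]-2-methoxyethenyl trifluoromethanesulfonate | CO/C=C(\OS(=O)(=O)C(F)(F)F)[C@H]1COc2c(ccc(OCc3ccccc3)c2OC)C1 | intermediate
12 | {(Z)-1-[(3R)-7-(benzyloxy)-8-methoxychroman-3-yl]-2-methoxyethenyl}trimethylstannane | CO/C=C(\[Sn](C)(C)C)[C@H]1COc2c(ccc(OCc3ccccc3)c2OC)C1 | intermediate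
13 | dimethyl squarate (3,4-dimethoxycyclobut-3-ene-1,2-dione) | COC1=C(OC)C(=O)C1=O | starting material
14 | 4-hydroxy-2,3-dimethoxycyclobut-2-en-1-one (racemic) | O=C1C(OC)=C(OC)C1O | intermediate
15 | 4-chloro-2,3-dimethoxycyclobut-2-en-1-one (racemic) | O=C1C(OC)=C(OC)C1Cl | intermediate
16 | 4-{(Z)-1-[(3S)-7-(benzyloxy)-8-methoxychroman-3-yl]-2-methoxyethenyl}-2,3-dimethoxycyclobut-2-en-1-one (both C4 epimers) | CO/C=C(\C1C(=O)C(OC)=C1OC)[C@H]1COc2c(ccc(OCc3ccccc3)c2OC)C1 | intermediate
17 | (3E,5Z)-5-[(3S)-7-(benzyloxy)-8-methoxychroman-3-yl]-2,3,6-trimethoxyhexa-1,3,5-trien-1-one | O=C=C(OC)/C(OC)=C\C(=C/OC)[C@H]1COc2c(ccc(OCc3ccccc3)c2OC)C1 | intermediate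
18 | 5-[(3S)-7-(benzyloxy)-8-methoxychroman-3-yl]-2,3,6-trimethoxycyclohexa-2,4-dien-1-one (both C6 epimers) | O=C1C(OC)=C(OC)C=C([C@H]2COc3c(ccc(OCc4ccccc4)c3OC)C2)C1OC | intermediate
19 | (3S)-7-(benzyloxy)-3-(3-hydroxy-2,4,5-trimethoxyphenyl)-8-methoxychroman | COc1cc([C@H]2COc3c(ccc(OCc4ccccc4)c3OC)C2)c(OC)c(O)c1OC | intermediate
20 | (3S)-3-(3-hydroxy-2,4,5-trimethoxyphenyl)-8-methoxychroman-7-ol | COc1cc([C@H]2COc3c(ccc(O)c3OC)C2)c(OC)c(O)c1OC | target

**Step count**

Total: 13 steps. Longest linear sequence: 11 steps (steps 1–9, 12, 13); steps 10 and 11 form the short second branch.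

**Steps most likely to fail**

Step 12. Tin-to-palladium transfer from the α-branched, enol-ether-type carbon may be slow, so that protodestannylation of 12 and thermal decay of 15 outpace the coupling. The fallback sets out from 12 and 13 and returns at 20; it replaces the palladium coupling by carbonyl addition.
- Tin–lithium exchange on 12 (MeLi, THF, −78 °C), addition to 13 and capping of the tertiary alkoxide with chloromethyl methyl ether should give 4-{(Z)-1-[(3S)-7-(benzyloxy)-8-methoxychroman-3-yl]-2-methoxyethenyl}-2,3-dimethoxy-4-(methoxymethoxy)cyclobut-2-en-1-one F1.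
- Heating in toluene at 110 °C should bring about the same 4π opening and 6π closure and give (3S)-7-(benzyloxy)-3-[3-hydroxy-2,4,5-trimethoxy-6-(methoxymethoxy)phenyl]-8-methoxychroman F2, in which the surplus C6′ oxygen is already differentiated from the 3′-hydroxyl.
- Benzylation (BnBr, K2CO3, DMF) should give the 3′-O-benzyl ether F3, and HCl in MeOH should remove the methoxymethyl group to give the 6′-phenol F4.
- Tf2O and pyridine should give the 6′-aryl triflate F5, and hydrogenolysis (H2, Pd/C, Et3N, MeOH) should remove the triflate and both benzyl groups to reach 20.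

Step 11. The activated C4–O bond may ionise with participation of the C2 methoxy group, leading to rearrangement into the cyclobutenedione series, and the chloride may hydrolyse on handling. The fallback sets out from 14 and returns at 19; it abandons the halide as activating group. Acetylation (Ac2O, pyridine, DMAP cat., 0 °C) should give 2,3-dimethoxy-4-oxocyclobut-2-en-1-yl acetate F6. This stable allylic ester should enter the same η3-complex by ionisation with zerovalent palladium and couple with 12 (Pd2(dba)3, LiCl, DMF, 50 °C then 100 °C) to give 19 through 16–18.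

Step 8. Deprotonation at C3 may compete with that at the OCH2 group; β-elimination of the ring aryloxide and reclosure would then erode the configuration, and enol triflate regiochemistry would be mixed. The fallback sets out from 7 and returns at 19; it moves the creation of the stereocentre behind the construction of ring B, so that no enolisable stereocentre meets base.
- Acid 7 is taken through the operations of steps 6–9 with the C3=C4 double bond in place: 7-(benzyloxy)-N,8-dimethoxy-N-methyl-2H-chromene-3-carboxamide F7, then 1-[7-(benzyloxy)-8-methoxy-2H-chromen-3-yl]-2-methoxyethan-1-one F8 (whose only α-protons are those of OCH2), then (Z)-1-[7-(benzyloxy)-8-methoxy-2H-chromen-3-yl]-2-methoxyethenyl trifluoromethanesulfonate F9, then {(Z)-1-[7-(benzyloxy)-8-methoxy-2H-chromen-3-yl]-2-methoxyethenyl}trimethylstannane F10.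
- Coupling of F10 with 15 under the conditions of step 12 should give 7-(benzyloxy)-3-(3-hydroxy-2,4,5-trimethoxyphenyl)-8-methoxy-2H-chromene F11; the chromene double bond is cross-conjugated and offers no second 6π pathway.
- Iridium-catalysed asymmetric hydrogenation of the trisubstituted C3=C4 bond ([Ir(cod)(L′)]BArF, L′ = (R)-4-tert-butyl-2-[2-(diphenylphosphanyl)phenyl]-4,5-dihydrooxazole, H2, CH2Cl2) should then set C3 and give 19.

**Further compounds**

F1 | step 12 | 4-{(Z)-1-[(3S)-7-(benzyloxy)-8-methoxychroman-3-yl]-2-methoxyethenyl}-2,3-dimethoxy-4-(methoxymethoxy)cyclobut-2-en-1-one | CO/C=C(\C1(OCOC)C(=O)C(OC)=C1OC)[C@H]1COc2c(ccc(OCc3ccccc3)c2OC)C1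
F2 | step 12 | (3S)-7-(benzyloxy)-3-[3-hydroxy-2,4,5-trimethoxy-6-(methoxymethoxy)phenyl]-8-methoxychroman | COCOc1c(OC)c(OC)c(O)c(OC)c1[C@H]1COc2c(ccc(OCc3ccccc3)c2OC)C1
F3 | step 12 | (3S)-7-(benzyloxy)-3-[3-(benzyloxy)-2,4,5-trimethoxy-6-(methoxymethoxy)phenyl]-8-methoxychroman | COCOc1c(OC)c(OC)c(OCc2ccccc2)c(OC)c1[C@H]1COc2c(ccc(OCc3ccccc3)c2OC)C1
F4 | step 12 | 4-(benzyloxy)-2-[(3S)-7-(benzyloxy)-8-methoxychroman-3-yl]-3,5,6-trimethoxyphenol | Oc1c(OC)c(OC)c(OCc2ccccc2)c(OC)c1[C@H]1COc2c(ccc(OCc3ccccc3)c2OC)C1
F5 | step 12 | 4-(benzyloxy)-2-[(3S)-7-(benzyloxy)-8-methoxychroman-3-yl]-3,5,6-trimethoxyphenyl trifluoromethanesulfonate | O=S(=O)(Oc1c(OC)c(OC)c(OCc2ccccc2)c(OC)c1[C@H]1COc2c(ccc(OCc3ccccc3)c2OC)C1)C(F)(F)F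
F6 | step 11 | 2,3-dimethoxy-4-oxocyclobut-2-en-1-yl acetate | CC(=O)OC1C(=O)C(OC)=C1OC
F7 | step 8 | 7-(benzyloxy)-N,8-dimethoxy-N-methyl-2H-chromene-3-carboxamide | CON(C)C(=O)C1=Cc2ccc(OCc3ccccc3)c(OC)c2OC1
F8 | step 8 | 1-[7-(benzyloxy)-8-methoxy-2H-chromen-3-yl]-2-methoxyethan-1-one | COCC(=O)C1=Cc2ccc(OCc3ccccc3)c(OC)c2OC1
F9 | step 8 | (Z)-1-[7-(benzyloxy)-8-methoxy-2H-chromen-3-yl]-2-methoxyethenyl trifluoromethanesulfonate | CO/C=C(\OS(=O)(=O)C(F)(F)F)C1=Cc2ccc(OCc3ccccc3)c(OC)c2OC1
F10 | step 8 | {(Z)-1-[7-(benzyloxy)-8-methoxy-2H-chromen-3-yl]-2-methoxyethenyl}trimethylstannane | CO/C=C(\[Sn](C)(C)C)C1=Cc2ccc(OCc3ccccc3)c(OC)c2OC1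
F11 | step 8 | 7-(benzyloxy)-3-(3-hydroxy-2,4,5-trimethoxyphenyl)-8-methoxy-2H-chromene | COc1cc(C2=Cc3ccc(OCc4ccccc4)c(OC)c3OC2)c(OC)c(O)c1OC
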